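**Assumption:** genipin (bulk commercial, enantiopure iridoid) is accepted as a commercial starting material, so this is a chiral-pool route in which both rings arrive intact. Iridoid numbering is used (O2 = ring oxygen, C10 = CH2 on C8, C11 = carbon on C4); β = the face of H-9, α = the opposite face. The target is 1β-O-isovaleryl (1S), 7β-OAc (7S), 8α-OH with 10β-CH2O-salicyl (8R), H-9β (9S). The route is a paper design and has not been run.

## Retrosynthetic overview

1. Target ⇐ phenol desilylation ⇐ C7 acetylation and C11 isovalerylation of the diene diol 13.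
2. 13 ⇐ Luche reduction of the dienone-enal 12 (sets C7, unveils C11-OH) ⇐ IBX oxidation/dehydrogenation of the 7β,8α-diol 11 (creates C5=C6).
3. 11 ⇐ ester-assisted opening, with inversion at C8, of the 7β,8β-epoxide 10 ⇐ convex-face epoxidation of alkene 9.
4. 9 ⇐ genipin by CO2Me → CHO adjustment (keeps the enol ether electron-poor and reducible late), C10 salicylation, C1 isovalerylation.
5. Ring order: no ring is built; the cis-fused cyclopenta[c]pyran with C1 and C9 configuration comes from genipin.

## Forward route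

**Step 1**
Reactants: 1 genipin
Product: 2, 1β,10-bis-O-TBS-genipin (methyl ester, 3,4- and 7,8-alkenes, H-5β, H-9β)
Conditions: TBSCl (2.5 equiv), imidazole, DMAP (cat.), DMF, 0 °C → rt
Reagents that add atoms: TBSCl, CC(C)(C)[Si](C)(C)Cl
Why: Silylation of the primary allylic alcohol and the hemiacetal OH blocks both before hydride reduction; no stereocentre changes.

**Step 2**
Reactants: 2
Product: 3, the C11 primary allylic alcohol (4-CH2OH), 1β,10-bis-OTBS
Conditions: DIBAL-H (3 equiv), CH2Cl2, −78 °C; Rochelle salt work-up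
Reagents that add atoms: none
Why: DIBAL 1,2-reduction of the vinylogous carbonate ester to the allylic alcohol; silyl ether and silyl acetal are inert.

**Step 3**
Reactants: 3
Product: 4, the 4-carbaldehyde (β-alkoxy enal), 1β,10-bis-OTBS
Conditions: MnO2 (excess), CH2Cl2, rt
Reagents that add atoms: none
Why: MnO2 allylic oxidation gives a vinylogous formate, which keeps the enol ether electron-poor (tolerant of peracid, BF3, IBX) and can be reduced later in the presence of esters.

**Step 4**
Reactants: 4
Product: 5, (1R,4aS,7aS)-1-hydroxy-7-(hydroxymethyl)-1,4a,5,7a-tetrahydrocyclopenta[c]pyran-4-carbaldehyde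
Conditions: TBAF/AcOH (1:1, 2.5 equiv), THF, 0 °C
Reagents that add atoms: none
Why: Buffered fluoride desilylation frees both hydroxyls; the hemiacetal settles as the genipin-type 1β-OH.

**Step 5**
Reactants: 6 salicylic acid
Product: 7, 2-(tert-butyldimethylsilyloxy)benzoic acid
Conditions: TBSCl (2.2 equiv), imidazole, DMF, rt; then K2CO3, THF/MeOH/H2O, 0 °C; acidify to pH 4–5
Reagents that add atoms: TBSCl, CC(C)(C)[Si](C)(C)Cl
Why: Bis-silylation followed by selective hydrolysis of the labile silyl ester leaves the phenol masked for the later acylations.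

**Step 6**
Reactants: 5 and 7
Product: 8, the 10-O-[2-(TBSO)benzoyl] ester of 5 (1β-OH free)
Conditions: EDC·HCl, DMAP (0.1 equiv), CH2Cl2, −20 → 0 °C (1.0 equiv of 7)
Reagents that add atoms: none (7 is the acyl donor; EDC is not incorporated)
Why: Steglich esterification is selective for the primary allylic OH over the hindered, less nucleophilic hemiacetal OH.

**Step 7**
Reactants: 8
Product: 9, 1β-O-isovaleryl-10-O-[2-(TBSO)benzoyl] enal (3,4- and 7,8-alkenes, H-5β, H-9β)
Conditions: isovaleryl chloride, pyridine, DMAP (cat.), CH2Cl2, 0 °C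
Reagents that add atoms: isovaleryl chloride, CC(C)CC(Cl)=O
Why: Anomeric O-acylation traps the β-hemiacetal as the pseudo-axial 1β-acyloxy acetal (anomeric effect), the C1 configuration of the target.

**Step 8**
Reactants: 9
Product: 10, the 7β,8β-epoxide (C10 now α)
Conditions: mCPBA, NaHCO3, CH2Cl2, 0 °C
Reagents that add atoms: mCPBA, OOC(=O)c1cccc(Cl)c1
Why: Prilezhaev epoxidation of the only nucleophilic alkene from the convex β-face (the face of H-5 and H-9) of the cis-fused bicycle.

**Step 9**
Reactants: 10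
Product: 11, the 7β,8α-diol with 10β-CH2O-[2-(TBSO)benzoyl]
Conditions: BF3·OEt2 (1.5 equiv), CH2Cl2, −78 °C; then THF/H2O, NaHCO3; then Et3N (cat.), CH2Cl2, rt
Reagents that add atoms: water, O
Why: Lewis-acid epoxide opening with neighbouring-group participation: the C10 ester carbonyl attacks tertiary C8 from the α-face (5-exo, inversion) to give a dioxolanylium ion; hydrolysis and O8→O10 acyl equilibration leave 8α-OH, 7β-OH and the primary ester.

**Step 10**
Reactants: 11
Product: 12, the 5,6-en-7-one (cross-conjugated dienone-enal), 8α-OH, H-9β, esters intact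
Conditions: IBX (4 equiv), 4-methoxypyridine N-oxide (4 equiv), DMSO, 25 → 40 °C
Reagents that add atoms: none
Why: IBX oxidises the secondary carbinol to the α-ketol without diol cleavage, then IBX·MPO dehydrogenation (Nicolaou) through the only possible enol (C6; C8 is quaternary) installs C5=C6 in conjugation with the enol ether.

**Step 11**
Reactants: 12
Product: 13, the 3,5-diene-7β,8α,11-triol 1-isovalerate 10-[2-(TBSO)benzoate]
Conditions: NaBH4, CeCl3·7H2O, MeOH/THF, −78 °C; pH 7 buffer
Reagents that add atoms: none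
Why: Luche 1,2-reduction of the enone and the aldehyde; hydride should add to C7 from the α-face (anti to the β-CH2OAr on quaternary C8, reinforced by Ce chelation of the 8α-OH), giving the 7β-alcohol; esters are untouched.

**Step 12**
Reactants: 13
Product: 14, the 11-O-isovalerate (7β-OH and 8α-OH free)
Conditions: isovaleric anhydride (1.1 equiv), 2,4,6-collidine, DMAP (5 mol %), CH2Cl2, −40 °C
Reagents that add atoms: isovaleric anhydride, CC(C)CC(=O)OC(=O)CC(C)C
Why: Chemoselective acylation of the unhindered primary allylic alcohol over the neopentyl-type secondary and the tertiary alcohols.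

**Step 13**
Reactants: 14
Product: 15, the 7β-O-acetate (O-TBS-protected target)
Conditions: Ac2O, pyridine, DMAP (cat.), CH2Cl2, 0 °C
Reagents that add atoms: acetic anhydride, CC(=O)OC(C)=O
Why: DMAP-catalysed acetylation of the remaining secondary alcohol; the tertiary 8-OH does not react at 0 °C.

**Step 14**
Reactants: 15
Product: 16, the target
Conditions: TBAF/AcOH (1:1, 1.5 equiv), THF, −20 → 0 °C
Reagents that add atoms: none
Why: Buffered fluoride cleaves the aryl silyl ether rapidly under near-neutral conditions that spare the acyl acetal, the allylic esters and the diene.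

## Compound list

1 | Genipin | OCC1=CC[C@@H]2C(C(=O)OC)=CO[C@@H](O)[C@H]12 | starting material
2 | 1β,10-Bis-O-TBS-genipin | CC(C)(C)[Si](C)(C)OCC1=CC[C@@H]2C(C(=O)OC)=CO[C@@H](O[Si](C)(C)C(C)(C)C)[C@H]12 | intermediate
3 | 1β,10-Bis-O-TBS 11-alcohol | CC(C)(C)[Si](C)(C)OCC1=CC[C@@H]2C(CO)=CO[C@@H](O[Si](C)(C)C(C)(C)C)[C@H]12 | intermediate
4 | 1β,10-Bis-O-TBS 4-carbaldehyde | CC(C)(C)[Si](C)(C)OCC1=CC[C@@H]2C(C=O)=CO[C@@H](O[Si](C)(C)C(C)(C)C)[C@H]12 | intermediate
5 | 1β-Hydroxy-10-hydroxy 4-carbaldehyde | OCC1=CC[C@@H]2C(C=O)=CO[C@@H](O)[C@H]12 | intermediate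
6 | Salicylic acid | O=C(O)c1ccccc1O | starting material
7 | 2-(tert-Butyldimethylsilyloxy)benzoic acid | O=C(O)c1ccccc1O[Si](C)(C)C(C)(C)C | intermediate
8 | 10-O-[2-(TBSO)benzoyl] hemiacetal | O=C(OCC1=CC[C@@H]2C(C=O)=CO[C@@H](O)[C@H]12)c3ccccc3O[Si](C)(C)C(C)(C)C | intermediate
9 | 1β-O-Isovaleryl-10-O-[2-(TBSO)benzoyl] enal | O=C(OCC1=CC[C@@H]2C(C=O)=CO[C@@H](OC(=O)CC(C)C)[C@H]12)c3ccccc3O[Si](C)(C)C(C)(C)C | intermediate
10 | 7β,8β-Epoxide | O=C(OC[C@@]14O[C@H]4C[C@@H]2C(C=O)=CO[C@@H](OC(=O)CC(C)C)[C@H]12)c3ccccc3O[Si](C)(C)C(C)(C)C | intermediate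
11 | 7β,8α-Diol 10-aroate | O=C(OC[C@@]1(O)[C@@H](O)C[C@@H]2C(C=O)=CO[C@@H](OC(=O)CC(C)C)[C@H]12)c3ccccc3O[Si](C)(C)C(C)(C)C | intermediate
12 | 5,6-En-7-one (dienone-enal), 8α-OH | O=C(OC[C@@]1(O)C(=O)C=C2C(C=O)=CO[C@@H](OC(=O)CC(C)C)[C@H]12)c3ccccc3O[Si](C)(C)C(C)(C)C | intermediate
13 | 3,5-Diene-7β,8α,11-triol 1-isovalerate 10-aroate | O=C(OC[C@@]1(O)[C@@H](O)C=C2C(CO)=CO[C@@H](OC(=O)CC(C)C)[C@H]12)c3ccccc3O[Si](C)(C)C(C)(C)C | intermediate
14 | 11-O-Isovalerate of 13 | O=C(OC[C@@]1(O)[C@@H](O)C=C2C(COC(=O)CC(C)C)=CO[C@@H](OC(=O)CC(C)C)[C@H]12)c3ccccc3O[Si](C)(C)C(C)(C)C | intermediate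
15 | 7β-O-Acetate | O=C(OC[C@@]1(O)[C@@H](OC(C)=O)C=C2C(COC(=O)CC(C)C)=CO[C@@H](OC(=O)CC(C)C)[C@H]12)c3ccccc3O[Si](C)(C)C(C)(C)C | intermediate
16 | Target | CC(=O)O[C@H]1C=C2C(COC(=O)CC(C)C)=CO[C@@H](OC(=O)CC(C)C)[C@@H]2[C@@]1(O)COC(=O)c1ccccc1O | target

## Totals

Total steps: 14. Longest linear sequence: 13 (genipin → 16; step 5 is a one-step side branch).

## Steps most likely to fail, with fallbacks

1. **Steps 8–9 (C8 configuration).** The route relies on β-face epoxidation and clean ester-assisted inversion at tertiary C8. Fallback: switch to reagent control with retention at C8. Keep C10-OH free (C1 already acylated), run a Sharpless asymmetric epoxidation to the 7α,8α-epoxide, open it at C7 with Ti(OiPr)4 and acid 7, then shift the acyl group from O7 to O10 to reach the same diol 11.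

2. **Step 10 (IBX dehydrogenation).** The dienone may over-oxidise or lose the C1 ester by E1cB from the γ-acidic C9-H. Fallback: avoid the ketone altogether. Convert a 7α,8α-epoxide to the 8α-hydroxy-6,7-ene (PhSe⁻ opening, selenoxide elimination), then use a Schenck ene reaction (O2, TPP, hν; PPh3). The only allylic hydrogen is H-5β, so suprafacial abstraction gives C5=C6 and 7β-OH directly.

3. **Step 11 (C7 facial selectivity in the Luche reduction; acid-labile product).** Fallback: use the wrong epimer productively. After C11 isovalerylation, Mitsunobu inversion of the 7α-alcohol with AcOH (DIAD, PPh3) installs the 7β-acetate directly, replacing step 13.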